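The target is an all-equatorial piperidine (ring N1, C2–C6): C2 methyl, C3 hydroxyl, C6 side chain. Only C6 cannot be epimerised, so everything rests on closing the ring at C3–C4 by a Dieckmann condensation, reading the C3 oxygen as the ester carbonyl of an N-bound alanine unit, and letting C2 and C3 settle relative to C6 afterwards. In one operation the enolate of a 4-aminobutanoate arm attacks that carbonyl, forming the C3–C4 bond and the six-membered 3-oxo-4-carboxylate. The precursor is an acyclic N-benzyl tertiary amino diester: (2R)-alanine ethyl ester, tert-butyl butanoate arm, and the C16 chain with both carbinols as benzyl ethers.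

Key step: step 13

Remark: a six-membered Claisen closure needs a 4-aminobutanoate arm (two CH2 groups between the N-bearing carbon and the ester carbon), so the imine partner is a four-carbon 4-oxobutanoate; a hex-5-enal-derived arm would be one carbon too long and would close a seven-membered ring. tert-Butyl 4-oxobutanoate, vinylmagnesium bromide solution and (R)-tert-butanesulfinamide are taken as catalogue materials.

Step 1
Reactants: 1 11-bromoundec-1-ene; 2 (S)-propylene oxide
Product: 4 (2S)-tetradec-13-en-2-ol, via undec-10-enylmagnesium bromide 3 (not isolated)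
Conditions: Mg, THF, 40 °C; then CuI (10 mol %), 2, −30 °C → rt; H2O (aq NH4Cl work-up)
Reagents that add atoms: none
Why: Copper-catalysed Grignard opening of a terminal epoxide by SN2 attack at the CH2 carbon, so the (S) carbinol of 2 is carried unchanged into 4 and the terminal alkene is inert.

Step 2
Reactants: 4 (2S)-tetradec-13-en-2-ol
Product: 5 (2S)-12-(oxiran-2-yl)dodecan-2-ol (both epimers at the oxirane carbon)
Conditions: mCPBA, NaHCO3, CH2Cl2, 0 °C → rt
Reagents that add atoms: meta-chloroperoxybenzoic acid (mCPBA), OOC(=O)c1cccc(Cl)c1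
Why: Prilezhaev epoxidation of the isolated terminal alkene; no facial control is expected or needed because the oxirane centre is resolved in step 3.

Step 3
Reactants: 5 (2S)-12-(oxiran-2-yl)dodecan-2-ol (epimer mixture)
Product: 6 (2S)-12-[(2S)-oxiran-2-yl]dodecan-2-ol
Conditions: (S,S)-(salen)Co(OAc) (0.5 mol %), H2O (0.55 equiv), THF, 0 °C → rt
Reagents that add atoms: none
Why: Jacobsen hydrolytic kinetic resolution: the (S,S) trivalent cobalt salen acetate complex (salen = N,N′-bis(3,5-di-tert-butylsalicylidene)cyclohexane-1,2-diamine dianion) should hydrolyse the (R)-oxirane epimer to the polar triol much faster, leaving 6 with the oxirane carbon S; the yield ceiling is half of the material, and the remote alcohol does not interfere.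

Step 4
Reactants: 6 (2S)-12-[(2S)-oxiran-2-yl]dodecan-2-ol; 7 vinylmagnesium bromide
Product: 8 (4S,15S)-hexadec-1-ene-4,15-diol
Conditions: 7 (3 equiv), CuI (20 mol %), THF, −40 → −10 °C; H2O (aq NH4Cl work-up)
Reagents that add atoms: none
Why: Copper-catalysed SN2 opening of the terminal epoxide at CH2 by the vinyl Grignard reagent (one equivalent is consumed by the free hydroxyl), which leaves the (S) oxirane carbon untouched as the homoallylic carbinol.

Step 5
Reactants: 8 (4S,15S)-hexadec-1-ene-4,15-diol
Product: 9 (4S,15S)-4,15-bis(benzyloxy)hexadec-1-ene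
Conditions: NaH, BnBr, Bu4NI (cat.), THF/DMF, 0 °C → rt
Reagents that add atoms: benzyl bromide, BrCc1ccccc1
Why: Double Williamson etherification; benzyl ethers tolerate the Grignard, HCl, alkoxide, TFA and hydride steps that follow and leave together with N-benzyl in the final hydrogenolysis.

Step 6
Reactants: 9 (4S,15S)-4,15-bis(benzyloxy)hexadec-1-ene
Product: 11 (4S,15S)-4,15-bis(benzyloxy)hexadecan-1-ol, via B-alkyl-9-BBN adduct 10 (not isolated)
Conditions: 9-BBN, THF, 0 °C → rt; then NaOH, H2O2, 0 °C → rt
Reagents that add atoms: hydrogen peroxide, OO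
Why: Brown hydroboration–oxidation; the bulky borane places boron on the terminal carbon (anti-Markovnikov) and oxidation gives the primary alcohol.

Step 7
Reactants: 11 (4S,15S)-4,15-bis(benzyloxy)hexadecan-1-ol
Product: 12 (4S,15S)-4,15-bis(benzyloxy)-1-bromohexadecane
Conditions: CBr4, PPh3, CH2Cl2, 0 °C → rt
Reagents that add atoms: tetrabromomethane, BrC(Br)(Br)Br
Why: Appel reaction, SN2 displacement of the oxyphosphonium group at the primary carbon under neutral conditions that leave benzyl ethers alone.

Step 8
Reactants: 13 tert-butyl 4-oxobutanoate; 14 (R)-2-methylpropane-2-sulfinamide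
Product: 15 tert-butyl (4E)-4-{[(R)-tert-butylsulfinyl]imino}butanoate
Conditions: CuSO4 (anhydrous, 2 equiv), CH2Cl2, rt
Reagents that add atoms: none
Why: Dehydrative condensation of an aldehyde with the Ellman sulfinamide to the (E)-N-sulfinyl aldimine; the tert-butyl ester is untouched.

Step 9
Reactants: 12 (4S,15S)-4,15-bis(benzyloxy)-1-bromohexadecane; 15 tert-butyl (4E)-4-{[(R)-tert-butylsulfinyl]imino}butanoate
Product: 17 tert-butyl (4S,8S,19S)-8,19-bis(benzyloxy)-4-{[(R)-tert-butylsulfinyl]amino}icosanoate, via alkylmagnesium bromide 16 (not isolated)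
Conditions: Mg, Et2O, reflux; then 15 (1.3 equiv), CH2Cl2, −78 → −45 °C; H2O (aq NH4Cl work-up)
Reagents that add atoms: none
Why: Grignard addition to an N-tert-butanesulfinyl aldimine in a non-coordinating solvent through the six-membered chair transition state with magnesium on the sulfinyl oxygen, which should deliver the chain to the Si face of the (R)-sulfinyl imine and set C4 as S (minor epimer separable as a sulfinamide diastereomer), while low temperature and the bulk of the tert-butyl ester keep the ester out of the reaction.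

Step 10
Reactants: 18 ethyl (S)-lactate
Product: 19 ethyl (2S)-2-{[(trifluoromethyl)sulfonyl]oxy}propanoate
Conditions: Tf2O, 2,6-lutidine, CH2Cl2, −78 → 0 °C; used at once
Reagents that add atoms: trifluoromethanesulfonic anhydride, O=S(=O)(OS(=O)(=O)C(F)(F)F)C(F)(F)F
Why: O-Sulfonylation of the secondary alcohol; no bond to the stereocentre is broken, so the configuration is retained.

Step 11
Reactants: 17 tert-butyl (4S,8S,19S)-8,19-bis(benzyloxy)-4-{[(R)-tert-butylsulfinyl]amino}icosanoate; 19 ethyl (2S)-2-{[(trifluoromethyl)sulfonyl]oxy}propanoate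
Product: 21 tert-butyl (4S,8S,19S)-8,19-bis(benzyloxy)-4-{[(2R)-1-ethoxy-1-oxopropan-2-yl]amino}icosanoate, via ammonium chloride 20 (not isolated)
Conditions: HCl (4 M in dioxane), MeOH, 0 °C; evaporate; then 19 (1.3 equiv), iPr2NEt (3 equiv), CH2Cl2, 0 °C → rt
Reagents that add atoms: none
Why: Acidic methanolysis of the N–S bond (brief and cold, so tert-butyl ester and benzyl ethers survive) gives an ammonium salt that cannot lactamise, and the amine freed in the presence of the triflate undergoes SN2 N-alkylation with inversion, turning the (S)-lactate centre into the (2R)-alaninate; the hindered secondary amine should not alkylate twice.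

Step 12
Reactants: 21 tert-butyl (4S,8S,19S)-8,19-bis(benzyloxy)-4-{[(2R)-1-ethoxy-1-oxopropan-2-yl]amino}icosanoate
Product: 22 tert-butyl (4S,8S,19S)-4-{benzyl[(2R)-1-ethoxy-1-oxopropan-2-yl]amino}-8,19-bis(benzyloxy)icosanoate
Conditions: BnBr, K2CO3, NaI (cat.), MeCN, 70 °C
Reagents that add atoms: benzyl bromide, BrCc1ccccc1
Why: SN2 N-benzylation with Finkelstein activation; the resulting tertiary amine can no longer form a lactam, and the tert-butyl ester resists aminolysis while the amine is still secondary.

Step 13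
Reactants: 22 tert-butyl (4S,8S,19S)-4-{benzyl[(2R)-1-ethoxy-1-oxopropan-2-yl]amino}-8,19-bis(benzyloxy)icosanoate
Product: 24 tert-butyl (2S,6R)-1-benzyl-2-[(4S,15S)-4,15-bis(benzyloxy)hexadecyl]-5-hydroxy-6-methyl-1,2,3,6-tetrahydropyridine-4-carboxylate, via potassium enolate 23 (not isolated)
Conditions: KOtBu (2.2 equiv), THF (0.05 M), 0 °C → rt; then AcOH, 0 °C
Reagents that add atoms: none
Why: Dieckmann condensation (intramolecular Claisen), the reaction type that closes N-benzyl amino diesters to 1-benzyl-3-oxopiperidine-4-carboxylates: tert-butoxide reversibly deprotonates C2 of the butanoate arm, the ester enolate adds to the alaninate ethyl ester carbonyl, ethoxide leaves, and deprotonation of the new β-keto ester to its chelated potassium enolate 23 pulls the equilibrium forward. The one ring (N1, C2–C6 of the piperidine) closes in a 6-exo-trig mode by forming the C3–C4 bond. No stereocentre is created: C4 becomes an enol carbon, C6 has no acidic hydrogen, and any erosion at the methyl-bearing carbon is repaired in step 14. The selectivity needed is regiochemical only, and the substrate secures it three ways: the alternative closure (alaninate α-carbanion onto the butanoate carbonyl) would meet the poorly electrophilic tert-butyl ester and give a non-enolisable quaternary β-keto ester that reverts by retro-Claisen cleavage; the tertiary N-benzyl amine cannot form a lactam; and the tert-butyl ester resists transesterification by the liberated ethoxide.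

Step 14
Reactants: 24 tert-butyl (2S,6R)-1-benzyl-2-[(4S,15S)-4,15-bis(benzyloxy)hexadecyl]-5-hydroxy-6-methyl-1,2,3,6-tetrahydropyridine-4-carboxylate
Product: 26 (2R,6S)-1-benzyl-6-[(4S,15S)-4,15-bis(benzyloxy)hexadecyl]-2-methylpiperidin-3-one, via β-keto acid 25 (not isolated)
Conditions: TFA/CH2Cl2 (1:3), 0 °C → rt; evaporate; toluene, 80 °C; then K2CO3, MeOH, rt
Reagents that add atoms: none
Why: Acidolysis of the tert-butyl ester (loss of isobutene) and thermal decarboxylation of the β-keto acid through the cyclic six-membered transition state give the 3-piperidinone, and carbonate in methanol then equilibrates the enolisable C2 so that the methyl group should sit equatorial, cis to the fixed C6 chain (thermodynamic epimerisation, which the (2R)-alaninate already matches).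

Step 15
Reactants: 26 (2R,6S)-1-benzyl-6-[(4S,15S)-4,15-bis(benzyloxy)hexadecyl]-2-methylpiperidin-3-one
Product: 27 (2R,3S,6S)-1-benzyl-6-[(4S,15S)-4,15-bis(benzyloxy)hexadecyl]-2-methylpiperidin-3-ol
Conditions: NaBH4, MeOH, −20 °C → 0 °C
Reagents that add atoms: none
Why: Borohydride reduction of a chair-locked cyclic ketone: the small hydride should attack along the axial trajectory (past the nitrogen lone pair, avoiding torsional strain) and give the equatorial C3 alcohol, trans to the C2 methyl (3S); any C3 epimer is to be removed by chromatography at this lipophilic stage.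

Step 16
Reactants: 27 (2R,3S,6S)-1-benzyl-6-[(4S,15S)-4,15-bis(benzyloxy)hexadecyl]-2-methylpiperidin-3-ol
Product: 28 (2R,3S,6S)-6-[(4S,15S)-4,15-dihydroxyhexadecyl]-2-methylpiperidin-3-ol
Conditions: H2 (3 bar), Pd(OH)2/C, MeOH/AcOH (10:1), rt; then aq K2CO3
Reagents that add atoms: none
Why: Palladium-catalysed hydrogenolysis cleaves the N-benzyl and both O-benzyl groups in one operation (acid keeps the amine from inhibiting the catalyst) and touches no stereocentre.

Compound list
1 | 11-bromoundec-1-ene | C=CCCCCCCCCCBr | starting material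
2 | (S)-propylene oxide, (2S)-2-methyloxirane | C[C@H]1CO1 | starting material
3 | undec-10-enylmagnesium bromide | C=CCCCCCCCCC[Mg]Br | intermediate (not isolated)
4 | (2S)-tetradec-13-en-2-ol | C[C@H](O)CCCCCCCCCCC=C | intermediate
5 | (2S)-12-(oxiran-2-yl)dodecan-2-ol, both epimers at the oxirane carbon | C[C@H](O)CCCCCCCCCCC1CO1 | intermediate
6 | (2S)-12-[(2S)-oxiran-2-yl]dodecan-2-ol | C[C@H](O)CCCCCCCCCC[C@H]1CO1 | intermediate
7 | vinylmagnesium bromide | C=C[Mg]Br | starting material
8 | (4S,15S)-hexadec-1-ene-4,15-diol | C[C@H](O)CCCCCCCCCC[C@H](O)CC=C | intermediate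
9 | (4S,15S)-4,15-bis(benzyloxy)hexadec-1-ene | C[C@H](OCc1ccccc1)CCCCCCCCCC[C@H](OCc1ccccc1)CC=C | intermediate
10 | 9-[(4R,15S)-4,15-bis(benzyloxy)hexadecyl]-9-borabicyclo[3.3.1]nonane (same spatial arrangement as 9; the C4 descriptor changes because boron ranks below carbon) | C[C@H](OCc1ccccc1)CCCCCCCCCC[C@H](OCc1ccccc1)CCCB1C2CCCC1CCC2 | intermediate (not isolated)
11 | (4S,15S)-4,15-bis(benzyloxy)hexadecan-1-ol | C[C@H](OCc1ccccc1)CCCCCCCCCC[C@H](OCc1ccccc1)CCCO | intermediate
12 | (4S,15S)-4,15-bis(benzyloxy)-1-bromohexadecane | C[C@H](OCc1ccccc1)CCCCCCCCCC[C@H](OCc1ccccc1)CCCBr | intermediate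
13 | tert-butyl 4-oxobutanoate | CC(C)(C)OC(=O)CCC=O | starting material
14 | (R)-2-methylpropane-2-sulfinamide | CC(C)(C)[S@@](=O)N | starting material
15 | tert-butyl (4E)-4-{[(R)-tert-butylsulfinyl]imino}butanoate | CC(C)(C)OC(=O)CC/C=N/[S@](=O)C(C)(C)C | intermediate
16 | [(4S,15S)-4,15-bis(benzyloxy)hexadecyl]magnesium bromide | C[C@H](OCc1ccccc1)CCCCCCCCCC[C@H](OCc1ccccc1)CCC[Mg]Br | intermediate (not isolated)
17 | tert-butyl (4S,8S,19S)-8,19-bis(benzyloxy)-4-{[(R)-tert-butylsulfinyl]amino}icosanoate | C[C@H](OCc1ccccc1)CCCCCCCCCC[C@H](OCc1ccccc1)CCC[C@@H](CCC(=O)OC(C)(C)C)N[S@](=O)C(C)(C)C | intermediate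
18 | ethyl (S)-lactate, ethyl (2S)-2-hydroxypropanoate | C[C@H](O)C(=O)OCC | starting material
19 | ethyl (2S)-2-{[(trifluoromethyl)sulfonyl]oxy}propanoate | C[C@H](OS(=O)(=O)C(F)(F)F)C(=O)OCC | intermediate
20 | (4S,8S,19S)-8,19-bis(benzyloxy)-1-tert-butoxy-1-oxoicosan-4-aminium chloride | C[C@H](OCc1ccccc1)CCCCCCCCCC[C@H](OCc1ccccc1)CCC[C@@H](CCC(=O)OC(C)(C)C)[NH3+].[Cl-] | intermediate (not isolated)
21 | tert-butyl (4S,8S,19S)-8,19-bis(benzyloxy)-4-{[(2R)-1-ethoxy-1-oxopropan-2-yl]amino}icosanoate | C[C@H](OCc1ccccc1)CCCCCCCCCC[C@H](OCc1ccccc1)CCC[C@@H](CCC(=O)OC(C)(C)C)N[C@H](C)C(=O)OCC | intermediate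
22 | tert-butyl (4S,8S,19S)-4-{benzyl[(2R)-1-ethoxy-1-oxopropan-2-yl]amino}-8,19-bis(benzyloxy)icosanoate | C[C@H](OCc1ccccc1)CCCCCCCCCC[C@H](OCc1ccccc1)CCC[C@@H](CCC(=O)OC(C)(C)C)N(Cc1ccccc1)[C@H](C)C(=O)OCC | intermediate (key-step precursor)
23 | potassium (2R,6S)-1-benzyl-6-[(4S,15S)-4,15-bis(benzyloxy)hexadecyl]-4-(tert-butoxycarbonyl)-2-methyl-1,2,5,6-tetrahydropyridin-3-olate | C[C@H](OCc1ccccc1)CCCCCCCCCC[C@H](OCc1ccccc1)CCC[C@H]1CC(C(=O)OC(C)(C)C)=C([O-])[C@@H](C)N1Cc1ccccc1.[K+] | intermediate (not isolated)
24 | tert-butyl (2S,6R)-1-benzyl-2-[(4S,15S)-4,15-bis(benzyloxy)hexadecyl]-5-hydroxy-6-methyl-1,2,3,6-tetrahydropyridine-4-carboxylate | C[C@H](OCc1ccccc1)CCCCCCCCCC[C@H](OCc1ccccc1)CCC[C@H]1CC(C(=O)OC(C)(C)C)=C(O)[C@@H](C)N1Cc1ccccc1 | intermediate (key-step product)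
25 | (2S,6R)-1-benzyl-2-[(4S,15S)-4,15-bis(benzyloxy)hexadecyl]-5-hydroxy-6-methyl-1,2,3,6-tetrahydropyridine-4-carboxylic acid | C[C@H](OCc1ccccc1)CCCCCCCCCC[C@H](OCc1ccccc1)CCC[C@H]1CC(C(=O)O)=C(O)[C@@H](C)N1Cc1ccccc1 | intermediate (not isolated)
26 | (2R,6S)-1-benzyl-6-[(4S,15S)-4,15-bis(benzyloxy)hexadecyl]-2-methylpiperidin-3-one | C[C@H](OCc1ccccc1)CCCCCCCCCC[C@H](OCc1ccccc1)CCC[C@H]1CCC(=O)[C@@H](C)N1Cc1ccccc1 | intermediate
27 | (2R,3S,6S)-1-benzyl-6-[(4S,15S)-4,15-bis(benzyloxy)hexadecyl]-2-methylpiperidin-3-ol | C[C@H](OCc1ccccc1)CCCCCCCCCC[C@H](OCc1ccccc1)CCC[C@H]1CC[C@H](O)[C@@H](C)N1Cc1ccccc1 | intermediate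
28 | (2R,3S,6S)-6-[(4S,15S)-4,15-dihydroxyhexadecyl]-2-methylpiperidin-3-ol | C[C@H](O)CCCCCCCCCC[C@H](O)CCC[C@H]1CC[C@H](O)[C@@H](C)N1 | target

Total step count: 16. Longest linear sequence: 14 (steps 1–7, 9, 11–16); steps 8 and 10 are one-step side branches.

Steps most likely to fail

Step 13, the ring closure. The Claisen equilibrium may not be reached or may revert: attack on the hindered alaninate carbonyl is slow, retro-Claisen cleavage competes, and intermolecular condensation can take over at higher concentration. The fallback sets out from 22 and returns at 24, and replaces the equilibrium-driven condensation by a kinetically controlled enolate acylation on the same C3–C4 bond. Selective aminolysis of the ethyl ester of 22 with the chloromagnesium amide of N,O-dimethylhydroxylamine (MeNHOMe·HCl, iPrMgCl, THF, −20 °C; the tert-butyl ester is inert) should give the Weinreb amide tert-butyl (4S,8S,19S)-4-(benzyl{(2R)-1-[methoxy(methyl)amino]-1-oxopropan-2-yl}amino)-8,19-bis(benzyloxy)icosanoate F1. LDA (THF, −78 °C) should then deprotonate the less hindered CH2 beside the tert-butyl ester, and the lithium enolate should add to the amide carbonyl in the same 6-exo mode, N,O-dimethylhydroxylamine being released on work-up to give 24.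

Step 12, the N-benzylation. Substitution at a nitrogen flanked by two branched carbons may be too slow, so that prolonged heating lets lactamisation onto the tert-butyl ester or decomposition of benzyl bromide compete. The fallback sets out from 17 and returns at 22, and inverts the order of the two N–C bond formations. After the same HCl/MeOH cleavage of 17 to the ammonium chloride 20, condensation with benzaldehyde (Et3N, MgSO4, CH2Cl2) should give the imine tert-butyl (4S,8S,19S)-4-[(E)-benzylideneamino]-8,19-bis(benzyloxy)icosanoate F2. Reduction with NaBH4 in MeOH at 0 °C should give tert-butyl (4S,8S,19S)-4-(benzylamino)-8,19-bis(benzyloxy)icosanoate F3. This less hindered and more basic secondary amine is then alkylated with triflate 19 (iPr2NEt, CH2Cl2, rt) with the same inversion, giving 22.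

Step 15, the ketone reduction. Facial selectivity of hydride delivery may be poor if the N-benzyl group populates an axial orientation and shields the axial trajectory. The fallback sets out from 26 and returns at 28, and moves the reduction behind the debenzylation. Hydrogenolysis of 26 (H2, Pd(OH)2/C, MeOH, 1 equiv HCl) should give (2R,6S)-6-[(4S,15S)-4,15-dihydroxyhexadecyl]-2-methyl-3-oxopiperidin-1-ium chloride F4, an N–H piperidinone salt with an unencumbered chair. Reduction with NaBH4 (MeOH, −20 °C, then basic work-up) should then favour axial attack and give 28 directly, with the product purified by crystallisation of a salt.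

Further compounds
F1 | step 13 | tert-butyl (4S,8S,19S)-4-(benzyl{(2R)-1-[methoxy(methyl)amino]-1-oxopropan-2-yl}amino)-8,19-bis(benzyloxy)icosanoate | C[C@H](OCc1ccccc1)CCCCCCCCCC[C@H](OCc1ccccc1)CCC[C@@H](CCC(=O)OC(C)(C)C)N(Cc1ccccc1)[C@H](C)C(=O)N(C)OC
F2 | step 12 | tert-butyl (4S,8S,19S)-4-[(E)-benzylideneamino]-8,19-bis(benzyloxy)icosanoate | C[C@H](OCc1ccccc1)CCCCCCCCCC[C@H](OCc1ccccc1)CCC[C@@H](CCC(=O)OC(C)(C)C)/N=C/c1ccccc1
F3 | step 12 | tert-butyl (4S,8S,19S)-4-(benzylamino)-8,19-bis(benzyloxy)icosanoate | C[C@H](OCc1ccccc1)CCCCCCCCCC[C@H](OCc1ccccc1)CCC[C@@H](CCC(=O)OC(C)(C)C)NCc1ccccc1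
F4 | step 15 | (2R,6S)-6-[(4S,15S)-4,15-dihydroxyhexadecyl]-2-methyl-3-oxopiperidin-1-ium chloride | C[C@H](O)CCCCCCCCCC[C@H](O)CCC[C@H]1CCC(=O)[C@@H](C)[NH2+]1.[Cl-]
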